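**Plan**

- Labdane numbering is used throughout: ring A = C1–C5 and C10, ring B = C5–C10, C17 = formyl carbon on C8, C11–C16 = side chain on C9 (C15 ester, C16 CH2OAc). The feature that makes the key step possible: C8 and C9 each lie alpha to a carbon that can be carried at the carbonyl level (C17 and C11), so both are enol-type carbons, and ring B can be closed across C8–C9 once one of them is reversed in polarity at an anode.
- Retrosynthetic cuts, in order: C6–O (γ-oxidation of the enal), C12–C13 (B-alkyl Suzuki), C11=C12 (Wittig), C8–C9 (anodic coupling, ring B), C8=C17 (Peterson), C9=C11 (Wittig), C5–C6 (organolithium addition to the ring A ketone), C10–C9 (decarboxylative allylation).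
- Forward: ring A is bought as 2,2,6-trimethylcyclohexanone; C10 and then C5 are set; the C10 arm becomes a methyl enol ether and the C5 arm a ketene dithioacetal; ring B closes by anodic C8–C9 coupling. The ester-level C17 of the cyclised product is then moved, without any redox reagent, to the C7=C8 alkenyl dithiane (enal level); C11 becomes vinyl, the C13–C16 iodo enoate is coupled on, C17 is unmasked and the 6-hydroxyl is introduced last.
- Stereochemistry: C10 from the chiral phosphinooxazoline ligand on palladium; C5 from a hydroxyl-directed hydrogenation relayed from C10; C9 from the chair-like ring closure on the trans-1,2-disubstituted ring A; C6 from attack anti to the axial C4 and C10 methyl groups; C13=C14 from anti hydroiodination of the ynoate and a geometry-retaining coupling.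

Key step: step 13

Remark: enol ether 14 (and so 15, 16 and 19) is expected as an E-rich E/Z mixture; the E isomer is drawn and the mixture is carried on, because C11 becomes an acetal carbon in step 13 and both isomers should close to the same product.

**Route**

Step 1
Reactants: 1 2,2,6-trimethylcyclohexan-1-one; 2 allyl chloroformate
Product: 4 allyl 2,6,6-trimethylcyclohex-1-en-1-yl carbonate, via lithium enolate 3 (not isolated)
Conditions: LiN(SiMe3)2, THF, 0 °C; then 2, −78 °C to rt
Reagents that add atoms: none
Why: Only C6 of the ketone carries an alpha proton, so a single tetrasubstituted enolate forms, and the hard acyl chloride reacts at oxygen (O-acylation to the allyl enol carbonate).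

Step 2
Reactants: 4 allyl 2,6,6-trimethylcyclohex-1-en-1-yl carbonate
Product: 5 (S)-2-allyl-2,6,6-trimethylcyclohexan-1-one
Conditions: Pd2(dba)3 (2.5 mol%), (S)-t-BuPHOX [(S)-4-tert-butyl-2-(2-diphenylphosphinophenyl)-4,5-dihydrooxazole, 6 mol%], THF, 25 °C
Reagents that add atoms: none
Why: Decarboxylative asymmetric allylic alkylation (Tsuji type): zerovalent palladium ionises the allyl carbonate, CO2 leaves and the enolate couples with the π-allyl fragment inside the chiral P,N ligand sphere, which sets the quaternary C10; the (S) ligand is the enantiomer known to give the (S) ketone with this substrate class, the configuration the target needs.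

Step 3
Reactants: 5 (S)-2-allyl-2,6,6-trimethylcyclohexan-1-one
Product: 6 (S)-2,2,6-trimethyl-6-[(E)-prop-1-en-1-yl]cyclohexan-1-one
Conditions: RuHCl(CO)(PPh3)3 (3 mol%), toluene, 80 °C
Reagents that add atoms: none
Why: Metal hydride alkene isomerisation: reversible Ru–H addition and β-hydride elimination move the terminal double bond one carbon inward to the more stable (E)-propenyl group, while the quaternary C10 blocks further migration and cannot epimerise.

Step 4
Reactants: 6 (S)-2,2,6-trimethyl-6-[(E)-prop-1-en-1-yl]cyclohexan-1-one; 7 tert-butyl(3-iodopropoxy)dimethylsilane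
Product: 9 1-[3-(tert-butyldimethylsilyloxy)propyl]-2,2,6-trimethyl-6-[(E)-prop-1-en-1-yl]cyclohexan-1-ol (both configurations at C5), via 3-(tert-butyldimethylsilyloxy)propyllithium 8 (not isolated)
Conditions: 7, t-BuLi (2.1 equiv), Et2O, −78 °C; then 6, −78 to 0 °C; H2O
Reagents that add atoms: none
Why: 1,2-Addition of a primary organolithium (from iodine–lithium exchange) to a ketone that has no alpha proton and so cannot enolise; the new carbinol centre C5 forms as a mixture that is irrelevant because C5 becomes sp2 in step 5.

Step 5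
Reactants: 9 tertiary alcohol
Product: 10 tert-butyldimethyl(3-{2,2,6-trimethyl-6-[(E)-prop-1-en-1-yl]cyclohexylidene}propoxy)silane (exocyclic C5=C6, E/Z mixture)
Conditions: SOCl2, pyridine, CH2Cl2, −20 to 0 °C
Reagents that add atoms: none
Why: Dehydration of a tertiary alcohol through its chlorosulfite (E2 with pyridine): C4 and C10 are quaternary, so the only β-hydrogens are on C6 and the exocyclic C5=C6 alkene is the only olefin that can form.

Step 6
Reactants: 10 exocyclic alkene
Product: 11 1-{2-[3-(tert-butyldimethylsilyloxy)propylidene]-1,3,3-trimethylcyclohexyl}propane-1,2-diol (syn diol, mixture at the two carbinol carbons)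
Conditions: OsO4 (2 mol%), N-methylmorpholine N-oxide, acetone/H2O, 0 °C to rt
Reagents that add atoms: osmium tetroxide (oxygen carrier), O=[Os](=O)(=O)=O; N-methylmorpholine N-oxide, C[N+]1([O-])CCOCC1; water, O
Why: Catalytic syn-dihydroxylation takes the accessible disubstituted propenyl group and leaves the trisubstituted C5=C6 alkene, which is screened on both faces by two quaternary neighbours; the two carbinol centres form without control and are removed in step 8.

Step 7
Reactants: 11 unsaturated diol
Product: 12 1-{2-[3-(tert-butyldimethylsilyloxy)propyl]-1,3,3-trimethylcyclohexyl}propane-1,2-diol (H5 cis to C9, C6 chain trans to C9)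
Conditions: [Ir(cod)(PCy3)(py)]PF6 (10 mol%), H2 (1 atm), CH2Cl2, rt
Reagents that add atoms: none
Why: Hydroxyl-directed homogeneous hydrogenation: the C9 hydroxyl, homoallylic to C5=C6 and fixed on C10, binds the cationic iridium centre so that both hydrogens reach the alkene on the face of the C9 arm, which places H5 cis to C9 and the C6 chain trans to C9 (cis to the C10 methyl) and makes the E and Z alkenes converge.

Step 8
Reactants: 12 saturated diol
Product: 13 (1R,2R)-2-[3-(tert-butyldimethylsilyloxy)propyl]-1,3,3-trimethylcyclohexane-1-carbaldehyde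
Conditions: NaIO4, THF/pH 7 buffer, rt
Reagents that add atoms: none
Why: Malaprade glycol cleavage of the vicinal diol gives the C9 aldehyde, which has no alpha proton and so cannot epimerise C10.

Step 9
Reactants: 13 aldehyde
Product: 14 tert-butyl(3-{2-[(E)-2-methoxyvinyl]-2,6,6-trimethylcyclohexyl}propoxy)dimethylsilane
Conditions: MeOCH2PPh3Cl, KN(SiMe3)2, THF, 0 °C; then 13, 0 °C to rt
Reagents that add atoms: (methoxymethyl)triphenylphosphonium chloride, [Cl-].COC[P+](c1ccccc1)(c1ccccc1)c1ccccc1
Why: Wittig olefination with the methoxymethylene ylide homologates the hindered but non-enolisable aldehyde to the methyl enol ether C9=C11, the E isomer being expected to dominate because the methoxy group avoids the quaternary C10.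

Step 10
Reactants: 14 silyl ether
Product: 15 3-{2-[(E)-2-methoxyvinyl]-2,6,6-trimethylcyclohexyl}propan-1-ol
Conditions: Bu4NF, THF, rt
Reagents that add atoms: none
Why: Fluoride desilylation of the primary silyl ether in a basic medium that leaves the acid-sensitive enol ether intact.

Step 11
Reactants: 15 alcohol
Product: 16 3-{2-[(E)-2-methoxyvinyl]-2,6,6-trimethylcyclohexyl}propanal
Conditions: (COCl)2, DMSO, CH2Cl2, −78 °C; then Et3N, −78 to 0 °C
Reagents that add atoms: none
Why: Swern oxidation of the primary alcohol to the C8 aldehyde under amine-buffered conditions that an enol ether tolerates.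

Step 12
Reactants: 16 aldehyde; 17 2-(trimethylsilyl)-1,3-dithiane
Product: 19 2-(3-{2-[(E)-2-methoxyvinyl]-2,6,6-trimethylcyclohexyl}propylidene)-1,3-dithiane, via 2-lithio-2-(trimethylsilyl)-1,3-dithiane 18 (not isolated)
Conditions: 17, n-BuLi, THF, −78 to −20 °C; then 16, −78 °C to rt
Reagents that add atoms: none
Why: Peterson olefination: the lithiated silyl dithiane adds to the aldehyde and the β-silyl alkoxide loses Me3SiOLi to give the ketene dithioacetal C8=C17 under basic conditions that spare the enol ether.

Step 13
Reactants: 19 enol ether / ketene dithioacetal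
Product: 20 2-[1-(dimethoxymethyl)-5,5,8a-trimethyldecahydronaphthalen-2-yl]-2-methoxy-1,3-dithiane (trans-decalin, C11 on C9 and C17 on C8 both equatorial)
Conditions: constant-current electrolysis (undivided cell, reticulated vitreous carbon anode, Pt cathode, about 2.1 F/mol), LiClO4 (0.1 M), 2,6-lutidine, MeOH/THF 3:7, rt
Reagents that add atoms: methanol, CO
Why: The C8=C17 ketene dithioacetal, the more easily oxidised of the two electron-rich alkenes, loses one electron at the anode and its radical cation is attacked at C8 by the enol ether carbon C9; loss of a second electron and capture by methanol turn C11 into the dimethyl acetal and the sulfur-stabilised C17 cation into the 2-methoxy-1,3-dithiane. The closest known reaction type is the intramolecular anodic olefin coupling of ketene dithioacetal radical cations with enol ethers to five- and six-membered carbocycles. Ring B closes in a 6-exo mode with respect to both the C8=C17 and the C9=C11 double bond. C9 is set by a chair-like transition state that is fused trans to ring A through the fixed C5 and C10 centres and carries C11 pseudo-equatorial, so H9 comes out anti to the C10 methyl, and C8 is set in the same chair with C17 equatorial and trans to C11 (C8 becomes sp2 again in step 14). The step needs the dithioacetal to be oxidised before the enol ether, which its lower oxidation potential provides, and C–C bond formation to outrun methanol capture of the radical cation, which the three-atom tether held on a trans-1,2-disubstituted cyclohexane secures. 2,6-Lutidine keeps the medium from turning acidic, so the acetal and the ortho ester survive.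

Step 14
Reactants: 20 O,S,S-ortho ester
Product: 21 2-[1-(dimethoxymethyl)-5,5,8a-trimethyloctahydronaphthalen-2(1H)-ylidene]-1,3-dithiane
Conditions: pyridinium p-toluenesulfonate (10 mol%), 4 Å molecular sieves, toluene, 60 °C
Reagents that add atoms: none
Why: Acid-catalysed E1 loss of methanol from the ortho ester: the 1,3-dithian-2-ylium ion forms far more easily than the oxocarbenium ion of the dimethyl acetal and loses the C8 proton to give the ketene dithioacetal, while the sieves take up methanol.

Step 15
Reactants: 21 ketene dithioacetal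
Product: 23 2-[1-(dimethoxymethyl)-5,5,8a-trimethyl-1,4,4a,5,6,7,8,8a-octahydronaphthalen-2-yl]-1,3-dithiane, via dithiane-stabilised allyllithium 22 (not isolated)
Conditions: LiN(iPr)2, THF/HMPA, −78 °C; then MeOH, −78 °C
Reagents that add atoms: none
Why: Deconjugative protonation of a ketene dithioacetal: the amide base removes an allylic proton from the unhindered C7 methylene and not from the C9 methine next to the quaternary C10, and the sulfur-stabilised allyl anion is protonated kinetically at the dithiane carbon, which leaves the C7=C8 double bond, brings C17 to the aldehyde level and does not touch C9.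

Step 16
Reactants: 23 dimethyl acetal
Product: 24 2-(1,3-dithian-2-yl)-5,5,8a-trimethyl-1,4,4a,5,6,7,8,8a-octahydronaphthalene-1-carbaldehyde
Conditions: 10% aq. oxalic acid on SiO2, CH2Cl2, rt
Reagents that add atoms: water, O
Why: Mild acetal hydrolysis on oxalic acid-doped wet silica, under which the dithiane is stable and the β,γ-unsaturated aldehyde is expected neither to epimerise at C9 nor to move its double bond into conjugation.

Step 17
Reactants: 24 aldehyde
Product: 25 2-(5,5,8a-trimethyl-1-vinyl-1,4,4a,5,6,7,8,8a-octahydronaphthalen-2-yl)-1,3-dithiane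
Conditions: Ph3PCH3Br, KN(SiMe3)2, THF, 0 °C; then 24, −78 to 0 °C
Reagents that add atoms: methyltriphenylphosphonium bromide, [Br-].C[P+](c1ccccc1)(c1ccccc1)c1ccccc1
Why: Wittig methylenation: the small non-stabilised ylide adds to the aldehyde at low temperature faster than it can deprotonate C9, so the C9 configuration is kept and C11=C12 is in place.

Step 18
Reactants: 26 methyl 4-hydroxybut-2-ynoate
Product: 27 methyl (Z)-4-hydroxy-3-iodobut-2-enoate
Conditions: NaI, AcOH, 70 °C
Reagents that add atoms: sodium iodide, [Na+].[I-]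
Why: Hydroiodination of an ynoate: conjugate addition of iodide and anti protonation give the (Z)-3-iodo enoate with iodine cis to the ester and CH2OH trans to it, so lactonisation is impossible.

Step 19
Reactants: 27 iodo alcohol
Product: 28 methyl (Z)-4-acetoxy-3-iodobut-2-enoate
Conditions: Ac2O, pyridine, DMAP (cat.), CH2Cl2, 0 °C
Reagents that add atoms: acetic anhydride, CC(=O)OC(C)=O
Why: Acetylation of the primary allylic alcohol by DMAP-catalysed acyl transfer.

Step 20
Reactants: 25 vinyl decalin; 28 methyl (Z)-4-acetoxy-3-iodobut-2-enoate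
Product: 30 methyl (E)-3-(acetoxymethyl)-5-[2-(1,3-dithian-2-yl)-5,5,8a-trimethyl-1,4,4a,5,6,7,8,8a-octahydronaphthalen-1-yl]pent-2-enoate, via B-alkyl-9-BBN adduct 29 (not isolated)
Conditions: 9-BBN dimer, THF, 0 °C to rt; then 28, Pd(dppf)Cl2 (5 mol%), AsPh3, Cs2CO3, DMF/H2O, rt
Reagents that add atoms: none
Why: B-alkyl Suzuki–Miyaura coupling: 9-BBN adds only to the monosubstituted C11=C12 alkene with boron on C12, and zerovalent palladium inserts into the C–I bond much faster than it ionises the allylic acetate, then transmetalates and couples with retention of the alkene geometry, so the ester ends cis to C12 (E by the priority rules).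

Step 21
Reactants: 30 alkenyl dithiane
Product: 31 methyl (E)-3-(acetoxymethyl)-5-(2-formyl-5,5,8a-trimethyl-1,4,4a,5,6,7,8,8a-octahydronaphthalen-1-yl)pent-2-enoate
Conditions: MeI, CaCO3, MeCN/H2O 9:1, 45 °C
Reagents that add atoms: water, O
Why: S-Alkylative hydrolysis of the allylic dithiane: methylation at sulfur and attack of water release the C17 aldehyde in conjugation with C7=C8 under neutral, buffered conditions that leave the ester, the acetate and C9 untouched.

Step 22
Reactants: 31 enal
Product: 32 methyl (E)-3-(acetoxymethyl)-5-{5,5,8a-trimethyl-2-[(triethylsilyloxy)methylene]-1,2,4a,5,6,7,8,8a-octahydronaphthalen-1-yl}pent-2-enoate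
Conditions: Et3SiOTf, Et3N, CH2Cl2, −78 to 0 °C
Reagents that add atoms: triethylsilyl trifluoromethanesulfonate, CC[Si](CC)(CC)OS(=O)(=O)C(F)(F)F
Why: Soft enolisation of the enal: O-silylation and removal of the γ-proton at C6 by the amine give the 1-silyloxy diene, the only conjugated enol available because C9 lies off the conjugation path and the ester is far less acidic.

Step 23
Reactants: 32 silyl dienol ether
Product: 33 CNP0112124.1
Conditions: mCPBA, NaHCO3, CH2Cl2, −20 °C; then aq. citric acid, THF
Reagents that add atoms: 3-chloroperoxybenzoic acid, OOC(=O)c1cccc(Cl)c1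
Why: Vinylogous Rubottom oxidation: the peracid epoxidises the electron-rich terminal C6=C7 bond of the dienol ether on the face opposite the axial C4 and C10 methyl groups, and collapse of the epoxide with loss of the silyl group restores the C7=C8 enal and leaves the 6-hydroxyl equatorial, cis to H5, while the electron-poor C13=C14 enoate is not attacked.

**Compound list**

1 | 2,2,6-trimethylcyclohexan-1-one (racemic) | CC1CCCC(C)(C)C1=O | starting material
2 | allyl chloroformate | C=CCOC(=O)Cl | starting material
3 | lithium 2,6,6-trimethylcyclohex-1-en-1-olate | [Li]OC1=C(C)CCCC1(C)C | intermediate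
4 | allyl 2,6,6-trimethylcyclohex-1-en-1-yl carbonate | C=CCOC(=O)OC1=C(C)CCCC1(C)C | intermediate
5 | (S)-2-allyl-2,6,6-trimethylcyclohexan-1-one | C=CC[C@]1(C)CCCC(C)(C)C1=O | intermediate
6 | (S)-2,2,6-trimethyl-6-[(E)-prop-1-en-1-yl]cyclohexan-1-one | C/C=C/[C@]1(C)CCCC(C)(C)C1=O | intermediate
7 | tert-butyl(3-iodopropoxy)dimethylsilane | CC(C)(C)[Si](C)(C)OCCCI | starting material
8 | 3-(tert-butyldimethylsilyloxy)propyllithium | [Li]CCCO[Si](C)(C)C(C)(C)C | intermediate
9 | 1-[3-(tert-butyldimethylsilyloxy)propyl]-2,2,6-trimethyl-6-[(E)-prop-1-en-1-yl]cyclohexan-1-ol; C10 as in 6, both configurations at the carbinol carbon C5 | C/C=C/[C@]1(C)CCCC(C)(C)C1(O)CCCO[Si](C)(C)C(C)(C)C | intermediate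
10 | tert-butyldimethyl(3-{2,2,6-trimethyl-6-[(E)-prop-1-en-1-yl]cyclohexylidene}propoxy)silane; C10 as in 6, exocyclic C5=C6 as E/Z mixture | C/C=C/[C@]1(C)CCCC(C)(C)C1=CCCO[Si](C)(C)C(C)(C)C | intermediate
11 | 1-{2-[3-(tert-butyldimethylsilyloxy)propylidene]-1,3,3-trimethylcyclohexyl}propane-1,2-diol; C10 as in 6, syn diol, mixture at the two carbinol carbons | CC(O)C(O)[C@]1(C)CCCC(C)(C)C1=CCCO[Si](C)(C)C(C)(C)C | intermediate
12 | 1-{2-[3-(tert-butyldimethylsilyloxy)propyl]-1,3,3-trimethylcyclohexyl}propane-1,2-diol; H5 cis to the diol-bearing carbon C9, silyloxypropyl chain trans to C9 and cis to the C10 methyl | CC(O)C(O)[C@]1(C)CCCC(C)(C)[C@H]1CCCO[Si](C)(C)C(C)(C)C | intermediate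
13 | (1R,2R)-2-[3-(tert-butyldimethylsilyloxy)propyl]-1,3,3-trimethylcyclohexane-1-carbaldehyde; formyl and side chain trans | O=C[C@]1(C)CCCC(C)(C)[C@H]1CCCO[Si](C)(C)C(C)(C)C | intermediate
14 | tert-butyl(3-{2-[(E)-2-methoxyvinyl]-2,6,6-trimethylcyclohexyl}propoxy)dimethylsilane; ring centres as in 13 | CO/C=C/[C@]1(C)CCCC(C)(C)[C@H]1CCCO[Si](C)(C)C(C)(C)C | intermediate
15 | 3-{2-[(E)-2-methoxyvinyl]-2,6,6-trimethylcyclohexyl}propan-1-ol; ring centres as in 13 | CO/C=C/[C@]1(C)CCCC(C)(C)[C@H]1CCCO | intermediate
16 | 3-{2-[(E)-2-methoxyvinyl]-2,6,6-trimethylcyclohexyl}propanal; ring centres as in 13 | CO/C=C/[C@]1(C)CCCC(C)(C)[C@H]1CCC=O | intermediate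
17 | 2-(trimethylsilyl)-1,3-dithiane | C[Si](C)(C)C1SCCCS1 | starting material
18 | 2-lithio-2-(trimethylsilyl)-1,3-dithiane | [Li]C1([Si](C)(C)C)SCCCS1 | intermediate
19 | 2-(3-{2-[(E)-2-methoxyvinyl]-2,6,6-trimethylcyclohexyl}propylidene)-1,3-dithiane; ring centres as in 13, C9 arm and C6 arm trans (precursor of the key step) | CO/C=C/[C@]1(C)CCCC(C)(C)[C@H]1CCC=C2SCCCS2 | intermediate
20 | 2-[1-(dimethoxymethyl)-5,5,8a-trimethyldecahydronaphthalen-2-yl]-2-methoxy-1,3-dithiane; trans-decalin, H5 and H9 anti to the C10 methyl, C11 (on C9) and C17 (on C8) equatorial and trans (product of the key step) | COC(OC)[C@@H]1[C@@H](C3(OC)SCCCS3)CC[C@@H]2C(C)(C)CCC[C@@]12C | intermediate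
21 | 2-[1-(dimethoxymethyl)-5,5,8a-trimethyloctahydronaphthalen-2(1H)-ylidene]-1,3-dithiane; C5, C9, C10 as in 20 | COC(OC)[C@@H]1C(=C3SCCCS3)CC[C@@H]2C(C)(C)CCC[C@@]12C | intermediate
22 | 2-lithio-2-[1-(dimethoxymethyl)-5,5,8a-trimethyl-1,4,4a,5,6,7,8,8a-octahydronaphthalen-2-yl]-1,3-dithiane (allyl anion over C7–C8–C17) | COC(OC)[C@@H]1C(C3([Li])SCCCS3)=CC[C@@H]2C(C)(C)CCC[C@@]12C | intermediate
23 | 2-[1-(dimethoxymethyl)-5,5,8a-trimethyl-1,4,4a,5,6,7,8,8a-octahydronaphthalen-2-yl]-1,3-dithiane; C7=C8, C5, C9, C10 as in 20 | COC(OC)[C@@H]1C(C3SCCCS3)=CC[C@@H]2C(C)(C)CCC[C@@]12C | intermediate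
24 | 2-(1,3-dithian-2-yl)-5,5,8a-trimethyl-1,4,4a,5,6,7,8,8a-octahydronaphthalene-1-carbaldehyde; C5, C9, C10 as in 20 | O=C[C@@H]1C(C3SCCCS3)=CC[C@@H]2C(C)(C)CCC[C@@]12C | intermediate
25 | 2-(5,5,8a-trimethyl-1-vinyl-1,4,4a,5,6,7,8,8a-octahydronaphthalen-2-yl)-1,3-dithiane; C5, C9, C10 as in 20 | C=C[C@@H]1C(C3SCCCS3)=CC[C@@H]2C(C)(C)CCC[C@@]12C | intermediate
26 | methyl 4-hydroxybut-2-ynoate | COC(=O)C#CCO | starting material
27 | methyl (Z)-4-hydroxy-3-iodobut-2-enoate | COC(=O)/C=C(\I)CO | intermediate
28 | methyl (Z)-4-acetoxy-3-iodobut-2-enoate | COC(=O)/C=C(\I)COC(C)=O | intermediate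
29 | 9-{2-[2-(1,3-dithian-2-yl)-5,5,8a-trimethyl-1,4,4a,5,6,7,8,8a-octahydronaphthalen-1-yl]ethyl}-9-borabicyclo[3.3.1]nonane | C(C[C@@H]1C(C3SCCCS3)=CC[C@@H]2C(C)(C)CCC[C@@]12C)B4C5CCCC4CCC5 | intermediate
30 | methyl (E)-3-(acetoxymethyl)-5-[2-(1,3-dithian-2-yl)-5,5,8a-trimethyl-1,4,4a,5,6,7,8,8a-octahydronaphthalen-1-yl]pent-2-enoate | COC(=O)/C=C(\CC[C@@H]1C(C3SCCCS3)=CC[C@@H]2C(C)(C)CCC[C@@]12C)COC(C)=O | intermediate
31 | methyl (E)-3-(acetoxymethyl)-5-(2-formyl-5,5,8a-trimethyl-1,4,4a,5,6,7,8,8a-octahydronaphthalen-1-yl)pent-2-enoate | COC(=O)/C=C(\CC[C@@H]1C(C=O)=CC[C@@H]2C(C)(C)CCC[C@@]12C)COC(C)=O | intermediate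
32 | methyl (E)-3-(acetoxymethyl)-5-{5,5,8a-trimethyl-2-[(triethylsilyloxy)methylene]-1,2,4a,5,6,7,8,8a-octahydronaphthalen-1-yl}pent-2-enoate; C6=C7 and C8=C17 diene | COC(=O)/C=C(\CC[C@@H]1C(=CO[Si](CC)(CC)CC)C=C[C@@H]2C(C)(C)CCC[C@@]12C)COC(C)=O | intermediate
33 | CNP0112124.1, methyl (E)-3-(acetoxymethyl)-5-(2-formyl-4-hydroxy-5,5,8a-trimethyl-1,4,4a,5,6,7,8,8a-octahydronaphthalen-1-yl)pent-2-enoate; 6-OH equatorial, on the face opposite the C10 methyl | COC(=O)/C=C(\CC[C@@H]1C(C=O)=C[C@@H](O)[C@@H]2C(C)(C)CCC[C@@]12C)COC(C)=O | target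

**Step count and risks**

Total: 23 steps. Longest linear sequence: 21 steps (steps 1–17 and 20–23); steps 18–19 make the iodo enoate 28.

Steps most likely to fail:

Step 13. The enol ether arm may also close through the chair in which C11 is pseudo-axial, giving low facial selectivity at C9; C9 cannot be equilibrated later, because next to the C7=C8 double bond the wanted configuration is not clearly the favoured one. The fallback replaces kinetic by thermodynamic control; it sets out from 20 (as a C9 mixture) and returns at 25. Treatment of 20 with I2 and NaHCO3 in methanol, then water, should give methyl 1-(dimethoxymethyl)-5,5,8a-trimethyldecahydronaphthalene-2-carboxylate F1. Hydrolysis of its acetal on oxalic acid-doped wet silica should give methyl 1-formyl-5,5,8a-trimethyldecahydronaphthalene-2-carboxylate F2, in which C8 and C9 are both alpha to carbonyl groups; DBU in CH2Cl2 should then equilibrate it to the isomer with both substituents equatorial. Wittig methylenation (Ph3PCH3Br, KN(SiMe3)2) should give methyl 5,5,8a-trimethyl-1-vinyldecahydronaphthalene-2-carboxylate F3. Me2AlS(CH2)3SAlMe2 in hot toluene should convert the ester into 2-(5,5,8a-trimethyl-1-vinyloctahydronaphthalen-2(1H)-ylidene)-1,3-dithiane F4. LiN(iPr)2/HMPA at −78 °C, where the C7 methylene is expected to be removed faster than the hindered C9 methine, followed by methanol, should then give 25.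

Step 4. Addition to the doubly neopentyl carbonyl group may stall or be outrun by β-hydride reduction. The fallback uses an allyl Grignard reagent, which adds through a six-membered transition state even to very hindered ketones, and builds the chain afterwards; it sets out from 6 and returns at 9. Allylmagnesium bromide in Et2O should give 1-allyl-2,2,6-trimethyl-6-[(E)-prop-1-en-1-yl]cyclohexan-1-ol F5. 9-BBN, which takes only the terminal alkene, then NaOH/H2O2 should give 1-(3-hydroxypropyl)-2,2,6-trimethyl-6-[(E)-prop-1-en-1-yl]cyclohexan-1-ol F6. Silylation of the primary hydroxyl with t-BuMe2SiCl and imidazole should give 9.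

Step 23. The peracid may attack the enol ether bond C8=C17 (alpha oxidation) instead of the remote C6=C7 bond. The fallback separates deconjugation, epoxidation and opening; it sets out from 32 and returns at 33. Bu4NF with acetic acid in THF at −78 °C should protonate the dienolate kinetically at C8 and give methyl (E)-3-(acetoxymethyl)-5-(2-formyl-5,5,8a-trimethyl-1,2,4a,5,6,7,8,8a-octahydronaphthalen-1-yl)pent-2-enoate F7, the β,γ-unsaturated aldehyde with the C6=C7 double bond. Dimethyldioxirane in acetone at 0 °C should epoxidise this isolated alkene anti to the axial C4 and C10 methyl groups and give the 6,7-epoxide F8. Et3N in CH2Cl2 should open it by E1cB elimination from C8 and give 33.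

Further compounds
F1 | step 13 | methyl 1-(dimethoxymethyl)-5,5,8a-trimethyldecahydronaphthalene-2-carboxylate (trans-decalin, mixture at C8 and C9) | COC(OC)C1C(C(=O)OC)CC[C@@H]2C(C)(C)CCC[C@@]12C
F2 | step 13 | methyl 1-formyl-5,5,8a-trimethyldecahydronaphthalene-2-carboxylate (formyl and ester equatorial and trans after equilibration) | O=C[C@@H]1[C@@H](C(=O)OC)CC[C@@H]2C(C)(C)CCC[C@@]12C
F3 | step 13 | methyl 5,5,8a-trimethyl-1-vinyldecahydronaphthalene-2-carboxylate | C=C[C@@H]1[C@@H](C(=O)OC)CC[C@@H]2C(C)(C)CCC[C@@]12C
F4 | step 13 | 2-(5,5,8a-trimethyl-1-vinyloctahydronaphthalen-2(1H)-ylidene)-1,3-dithiane | C=C[C@@H]1C(=C3SCCCS3)CC[C@@H]2C(C)(C)CCC[C@@]12C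
F5 | step 4 | 1-allyl-2,2,6-trimethyl-6-[(E)-prop-1-en-1-yl]cyclohexan-1-ol | C/C=C/[C@]1(C)CCCC(C)(C)C1(O)CC=C
F6 | step 4 | 1-(3-hydroxypropyl)-2,2,6-trimethyl-6-[(E)-prop-1-en-1-yl]cyclohexan-1-ol | C/C=C/[C@]1(C)CCCC(C)(C)C1(O)CCCO
F7 | step 23 | methyl (E)-3-(acetoxymethyl)-5-(2-formyl-5,5,8a-trimethyl-1,2,4a,5,6,7,8,8a-octahydronaphthalen-1-yl)pent-2-enoate (C6=C7, mixture at C8) | COC(=O)/C=C(\CC[C@@H]1C(C=O)C=C[C@@H]2C(C)(C)CCC[C@@]12C)COC(C)=O
F8 | step 23 | 6,7-epoxide of F7, oxygen anti to the C10 methyl | COC(=O)/C=C(\CC[C@@H]1C(C=O)[C@H]3O[C@H]3[C@@H]2C(C)(C)CCC[C@@]12C)COC(C)=O
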